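## Structural features

Tabularin (13) is a flavone. Benzo ring A (C4a, C5, C6, C7, C8, C8a) is fused to the 4-pyranone ring C (O1, C2, C3, C4), and C2 carries the 2,4,5-trimethoxyphenyl ring B through the C2–C1' bond. The molecule has no stereocentre and no hindered axis, so the whole problem is regiochemistry and the distinction of six oxygen substituents. Ring A bears OH at C5, OMe at C6 and OH at C7 and is unsubstituted at C8, while ring B bears three OMe groups that must outlive whatever frees the two phenols. The real difficulty is the orientation of ring C on ring A: a ring A ketone with two hydroxyls ortho to the acyl group can close to the 5,6,7- or to the 5,7,8-oxygenation pattern, and strong acid interconverts the two by ring opening and reclosure (Wessely–Moser rearrangement). A second difficulty is that the C6 methoxy, twisted out of plane between two oxygens, is the ether most easily lost to Lewis acids, so the C5 and C7 hydroxyls cannot come from late demethylation and must travel under groups that leave with mild protic acid. The key step exploits the local mirror plane of ring A through O1–C8a and C6–OMe: once C4–C4a is cut, O5 and O7 become equivalent, and C4a and C8 become equivalent C–H positions, each ortho to O1, ortho to one flanking oxygen and para to the other. Closure of ring C at carbon (C4–C4a), with O1–C2 already in place, can therefore give only one flavone and needs only one kind of protecting group. Fragile on the way are the push–pull enol ether O1–C2=C3 (acid plus nucleophile, hydroxide at C2), the acetal protecting groups (acid) and the very electron-rich phenol of ring A (oxidants).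

## Logic of the disconnections

**13 from 12.** Bonds cut: the two O–CH2 acetal bonds on O5 and O7. Reason: free hydroxyls at C5 and C7 would intercept the acylating agent of the ring closure, and they cannot be unveiled from methyl ethers without endangering the C6 methoxy. Gain: both oxygens carry the same group, so ring A keeps its mirror plane all the way back. Demand: release by dilute protic acid in an alcohol, far below the severity that opens ring C. Because the ring closure already ends in an acidic medium, the release is run in the same flask.

**12 from 10 (through 11).** Bond cut: C4–C4a, the key disconnection. Reason: it is the only cut of ring C that restores the mirror plane of ring A, so the 6-methoxy/8-methoxy question disappears instead of having to be answered. Gain: a bicyclic heteroaromatic with a fully differentiated ring A falls back to an open chain that joins a symmetric aryl ether to ring B. Demand: the acyl carbon must attack the ortho C–H of ring A and not ring B, both alkene isomers must funnel into the closure, and no Lewis acid may be used. In one sentence, ring C is closed at C4–C4a by intramolecular Friedel–Crafts acylation of 10, in which O1–C2 is already in place. The route most chemists would draw first closes ring C at O1–C2 from a ring A ketone, so that sentence does not fit it.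

**10 from 9.** Bond cut: none in the skeleton; acyl–OH is traced back to acyl–OMe. Reason: the ester is what makes the alkyne of the preceding step an acceptor. Gain: none in complexity, it only links two stages. Demand: hydroxide must attack the ester carbonyl and not C2.

**9 from 4 and 8.** Bond cut: O1–C2. Reason: this is the convergent cut, one piece holding all of ring A and the other all of ring B with C2, C3 and C4. Gain: two fragments of similar size, and the ring oxygen is defined by the only free hydroxyl of 4. Demand: conjugate addition of a phenoxide to an alkynoate whose acceptor carbon is deactivated by ring B.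

**8 from 6 and 7.** Bond cut: C2–C1'. Reason: sp–sp2 coupling delivers the three-carbon unit at its final oxidation level in one operation. Gain: ring B is reduced to a simple aryl halide. Demand: a coupling protocol that does not destroy the electron-poor alkyne 7.

**6 from 5.** Bond cut: C1'–I. Reason: the 2',4',5' pattern is the innate electrophilic substitution pattern of 5. Gain: a bulk arene as starting material. Demand: monohalogenation only.

**4 from 2 (through 3).** Bond cut: C8a–O1. Reason: this carbon is meta to both flanking oxygens and out of reach of electrophiles and of directed metalation, but it is the only unhindered aromatic C–H of 2. Gain: the tetraoxygenated ring A comes from a trioxygenated arene in one flask. Demand: sterically governed C–H functionalisation, and protecting groups that contain no aromatic C–H.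

**2 from 1.** Bonds cut: the two O–CH2 bonds. Reason: 1 already holds the OH/OMe/OH triad in its final arrangement. Gain: a commercial symmetric starting material. Demand: exhaustive alkylation of two equivalent hydroxyls.

## Other disconnections considered

**Alternative 1:** cut O1–C2 and C2–C3. This is the route that comes to mind first.
- Forward sequence: the o-hydroxyacetophenone A1 is O-aroylated with the acid chloride A2. Base moves the aroyl group from oxygen to the methyl carbon (Baker–Venkataraman rearrangement) to give the 1,3-diketone A3. Acid closes ring C at O1–C2 by cyclodehydration, and hydrogenolysis would end the route.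
- Ground for rejection: all the difficulty is pushed into A1. Its ring A must carry an acetyl group and four different oxygen functions.
- The two hydroxyls ortho to the acetyl group are both chelated and chemically alike. Which one stays free decides between 13 and its 8-methoxy isomer A4.
- Making A1 would cost several selective protection steps on a ring that has already lost its symmetry, and the acidic closure acts on a substrate able to equilibrate toward A4 if a benzyl group is lost.
- The chosen plan never breaks the symmetry before the ring is closed.

**Alternative 2:** cut C2–C1'.
- Forward key step: dehydrogenative coupling of the C2–H of chromone A5 with the C5–H of 5 (Pd(OAc)2, AgOAc, pivalic acid, heat). Divalent palladium metalates the arene and adds across C2=C3.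
- The site on 5 is well explained by its substitution pattern. However, the step does not touch the real problem, because ring C still has to be placed on ring A to make A5, most sensibly by the same C4–C4a closure from 4 and 7. The coupling would be an added step and not a simplification.
- Mechanistically, the electron richness that favours metalation of 5 also favours its oxidative homocoupling by the silver salt. The arene is normally needed in large excess. Hot carboxylic acid would strip the acetals of A5 and expose a chelating C5 hydroxyl next to the carbonyl.

**Alternative 3:** cut C4–C4a and O1–C2 at the same time.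
- Forward key step: thermal condensation of the unprotected triol A6 with the β-keto ester A7 (Mentzer-type pyrone synthesis).
- On paper this is the shortest plan. However, the order of events is C-acylation first and O-closure second.
- After acylation at either equivalent C–H of A6, two non-equivalent hydroxyls flank the new ketone, and nothing in the structure biases closure toward 13 over A4.
- The Pechmann mode (ring carbon attacking the ketone carbonyl) competes, the temperatures are very high, and A6 is air-sensitive and not a stock chemical.
- The chosen plan uses the same two bonds but fixes O1–C2 first on the only free hydroxyl, and that order is what makes the outcome unambiguous.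

Key step: step 7

Assumption: 9, 10 and 11 are drawn and named as the Z isomers (aryloxy group and carbonyl group on the same side of C2=C3). Step 5 may deliver both alkene isomers, which are carried on together because they converge in step 7.

## Steps

Step 1
Reactants: 1 2-methoxybenzene-1,3-diol (2-methoxyresorcinol)
Product: 2 2-methoxy-1,3-bis(methoxymethoxy)benzene
Conditions: NaH (2.4 equiv), MOMCl (2.4 equiv), DMF, 0 °C to rt
Reagents that add atoms: chloromethyl methyl ether (MOMCl), COCCl
Why: Williamson-type O-alkylation of two equivalent phenoxides, so no selectivity is asked for. The methoxymethyl (MOM) acetals contain no aromatic C–H, survive base, peroxide and the metal catalysts of later steps, and leave with protic acid without any Lewis acid that would threaten the C6 methoxy.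

Step 2
Reactants: 2 2-methoxy-1,3-bis(methoxymethoxy)benzene
Product: 4 4-methoxy-3,5-bis(methoxymethoxy)phenol, via aryl pinacolboronate 3 (not isolated)
Conditions: [Ir(OMe)(cod)]2 (1.5 mol %), 4,4'-di-tert-butyl-2,2'-bipyridine (3 mol %), B2pin2 (1.0 equiv), THF, 80 °C; then 30% aq. H2O2, aq. NaOH, 0 °C
Reagents that add atoms: bis(pinacolato)diboron, CC1(C)OB(OC1(C)C)B1OC(C)(C)C(C)(C)O1 (boryl group of 3); hydrogen peroxide, OO (phenol oxygen of 4)
Why: Sterically governed iridium-catalysed aromatic C–H borylation followed by C–B oxidation (one-pot arene-to-phenol sequence). In the 1,2,3-trisubstituted ring of 2 only C5–H has no ortho substituent, and 2 holds no other aromatic C–H. Alkaline peroxide turns 3 into 4 by 1,2-shift of the aryl group from boron to oxygen, under conditions to which the acetals are inert.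

Step 3
Reactants: 5 1,2,4-trimethoxybenzene
Product: 6 1-iodo-2,4,5-trimethoxybenzene
Conditions: NIS (1.05 equiv), CF3CO2H (10 mol %), MeCN, rt, dark
Reagents that add atoms: N-iodosuccinimide, O=C1CCC(=O)N1I
Why: Electrophilic aromatic iodination. C5 of 5 is para to the C2 methoxy and ortho to the C4 methoxy, C3 is crowded between two methoxy groups and C6 is activated by only one, so the 2',4',5' pattern of ring B follows from innate selectivity.

Step 4
Reactants: 6 1-iodo-2,4,5-trimethoxybenzene; 7 methyl prop-2-ynoate (methyl propiolate)
Product: 8 methyl 3-(2,4,5-trimethoxyphenyl)prop-2-ynoate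
Conditions: PdCl2(PPh3)2 (2 mol %), CuI (4 mol %), K2CO3 (2 equiv), 7 (3 equiv, slow addition), THF, 65 °C
Reagents that add atoms: none
Why: Sonogashira coupling of an aryl iodide with an electron-poor terminal alkyne. The inorganic base replaces the usual amine, which would add to 7 in Michael fashion, and 7 is used in excess because part of it is lost to oligomerisation.

Step 5
Reactants: 4 4-methoxy-3,5-bis(methoxymethoxy)phenol; 8 methyl 3-(2,4,5-trimethoxyphenyl)prop-2-ynoate
Product: 9 methyl (2Z)-3-[4-methoxy-3,5-bis(methoxymethoxy)phenoxy]-3-(2,4,5-trimethoxyphenyl)prop-2-enoate
Conditions: Cs2CO3 (20 mol %), DMF, 90 °C, Ar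
Reagents that add atoms: none
Why: Base-catalysed oxa-Michael addition of a phenoxide to an arylpropiolate (first stage of the Ruhemann flavone synthesis). 4 has a single free hydroxyl, so O1–C2 forms without ambiguity, and proton transfer from the next molecule of 4 carries the chain. The alkene geometry need not be controlled because both isomers converge in step 7.

Step 6
Reactants: 9 methyl (2Z)-3-[4-methoxy-3,5-bis(methoxymethoxy)phenoxy]-3-(2,4,5-trimethoxyphenyl)prop-2-enoate
Product: 10 (2Z)-3-[4-methoxy-3,5-bis(methoxymethoxy)phenoxy]-3-(2,4,5-trimethoxyphenyl)prop-2-enoic acid
Conditions: LiOH·H2O (3 equiv), THF/H2O 3:1, 40 °C; then cold 1 M HCl to pH 4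
Reagents that add atoms: lithium hydroxide, [Li+].[OH-]
Why: Saponification at the ester carbonyl. C2 is fully substituted and electronically deactivated by O1 and by the 2'- and 4'-methoxy groups, so addition–elimination there should be slower. The acetals are stable to base, and the acidification is kept cold and mild.

Step 7
Reactants: 10 (2Z)-3-[4-methoxy-3,5-bis(methoxymethoxy)phenoxy]-3-(2,4,5-trimethoxyphenyl)prop-2-enoic acid
Product: 13 tabularin, 5,7-dihydroxy-6-methoxy-2-(2,4,5-trimethoxyphenyl)-4H-chromen-4-one, via mixed trifluoroacetic anhydride 11 (not isolated), via bis-MOM flavone 12 (not isolated)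
Conditions: (CF3CO)2O (1.5 equiv), CH2Cl2 (0.02 M), 0 °C to rt; then MeOH, HCl (1.25 M in MeOH), 40 °C
Reagents that add atoms: trifluoroacetic anhydride, O=C(OC(=O)C(F)(F)F)C(F)(F)F (its trifluoroacetyl group is carried only by intermediate 11)
Why: The anhydride converts 10 into 11, whose acyl carbon (future C4), as such or as the acylium ion stabilised through C3=C2 by O1 and ring B, is attacked by an ortho C–H carbon of the aryloxy ring (future C4a), and proton loss from the Wheland intermediate gives 12; this is an intramolecular Friedel–Crafts acylation, the closing stage of the Ruhemann flavone synthesis from β-aryloxycinnamic acids. Ring C (C4, C3, C2, O1, C8a, C4a) closes in the 6-exo-trig mode at the anhydride carbonyl, at a carbon–carbon bond, and no stereocentre is formed. Site selectivity within ring A is not needed, because the two ortho C–H positions are related by the mirror plane of the aryloxy ring and both lead to 12; each is ortho to O1, ortho to one OMOM and para to the other, which should make it nucleophilic enough to react without a Lewis acid. Only the Z isomer can reach the ring carbon, but the liberated CF3CO2H protonates C3 reversibly to a cation at C2 stabilised by O1 and by the 2'- and 4'-methoxy groups, rotation about C2–C3 follows, and the E isomer drains into the closure (Curtin–Hammett situation). Closure onto ring B at C6' would need the E isomer, would form a strained five-membered enone ring, and would use a carbon activated by only one ortho methoxy on a ring that is being drained by the acyl cation, so ring A should win. High dilution, a small excess of anhydride and low temperature hold back intermolecular acylation and C-trifluoroacetylation, and after closure the C4 carbonyl deactivates C8. Methanol then destroys the excess anhydride, and the acid transfers both methoxymethyl groups to methanol (transacetalisation), so any acetal loss during the first stage is of no consequence. These conditions are far milder than those that open ring C, so the 5,6,7 pattern set by the closure should persist.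

## Compound list

1 | 2-methoxybenzene-1,3-diol | COc1c(O)cccc1O | starting material
2 | 2-methoxy-1,3-bis(methoxymethoxy)benzene | COCOc1cccc(OCOC)c1OC | intermediate
3 | 2-[4-methoxy-3,5-bis(methoxymethoxy)phenyl]-4,4,5,5-tetramethyl-1,3,2-dioxaborolane | COCOc1cc(B2OC(C)(C)C(C)(C)O2)cc(OCOC)c1OC | intermediate
4 | 4-methoxy-3,5-bis(methoxymethoxy)phenol | COCOc1cc(O)cc(OCOC)c1OC | intermediate
5 | 1,2,4-trimethoxybenzene | COc1ccc(OC)c(OC)c1 | starting material
6 | 1-iodo-2,4,5-trimethoxybenzene | COc1cc(OC)c(I)cc1OC | intermediate
7 | methyl prop-2-ynoate | C#CC(=O)OC | starting material
8 | methyl 3-(2,4,5-trimethoxyphenyl)prop-2-ynoate | COC(=O)C#Cc1cc(OC)c(OC)cc1OC | intermediate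
9 | methyl (2Z)-3-[4-methoxy-3,5-bis(methoxymethoxy)phenoxy]-3-(2,4,5-trimethoxyphenyl)prop-2-enoate | COC(=O)/C=C(\Oc1cc(OCOC)c(OC)c(OCOC)c1)c1cc(OC)c(OC)cc1OC | intermediate
10 | (2Z)-3-[4-methoxy-3,5-bis(methoxymethoxy)phenoxy]-3-(2,4,5-trimethoxyphenyl)prop-2-enoic acid | OC(=O)/C=C(\Oc1cc(OCOC)c(OC)c(OCOC)c1)c1cc(OC)c(OC)cc1OC | intermediate
11 | (2Z)-3-[4-methoxy-3,5-bis(methoxymethoxy)phenoxy]-3-(2,4,5-trimethoxyphenyl)prop-2-enoic trifluoroacetic anhydride | O=C(OC(=O)/C=C(\Oc1cc(OCOC)c(OC)c(OCOC)c1)c1cc(OC)c(OC)cc1OC)C(F)(F)F | intermediate
12 | 6-methoxy-5,7-bis(methoxymethoxy)-2-(2,4,5-trimethoxyphenyl)-4H-chromen-4-one | COCOc1cc2oc(-c3cc(OC)c(OC)cc3OC)cc(=O)c2c(OCOC)c1OC | intermediate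
13 | tabularin, 5,7-dihydroxy-6-methoxy-2-(2,4,5-trimethoxyphenyl)-4H-chromen-4-one | COc1cc(OC)c(-c2cc(=O)c3c(O)c(OC)c(O)cc3o2)cc1OC | target

## Step count and least certain steps

Total step count: 7. Longest linear sequence: 5 steps (1, 2, 5, 6, 7 from 1; equally 3, 4, 5, 6, 7 from 5).

**Step 7 (key step).**
- The medium turns acidic as the closure proceeds, while ring A and the enol ether are both very electron-rich. The most likely failures are:
  - premature loss of an acetal, with capture of the methoxymethyl cation by ring A;
  - C-trifluoroacetylation of ring A;
  - addition of trifluoroacetate at C2 with expulsion of the phenol;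
  - protodecarboxylation before activation;
  - lactonisation through the 2'-methoxy oxygen of the E isomer with loss of its methyl group.
- Fallback (sets out from 4 and 6, comes back at 12): ring C is assembled from three components under basic conditions. 4 is mono-iodinated with NIS at either of its equivalent ortho positions to 2-iodo-4-methoxy-3,5-bis(methoxymethoxy)phenol F1. 6 is coupled with trimethylsilylacetylene (PdCl2(PPh3)2, CuI, Et3N) to trimethyl[(2,4,5-trimethoxyphenyl)ethynyl]silane F2, which is desilylated (K2CO3, MeOH) to 1-ethynyl-2,4,5-trimethoxybenzene F3. F1, F3 and CO (1 atm) are joined with PdCl2(PPh3)2 in Et2NH (carbonylative Sonogashira coupling with in situ 6-endo closure by the only free hydroxyl) to give 12. This is then taken through the second stage of step 7.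

**Step 5.**
- The conjugate addition may be sluggish, because the 2'- and 4'-methoxy groups push electron density onto C2 and the ortho methoxy shields it.
- At the temperature then needed, the phenoxide may attack the ester carbonyl and release methoxide that competes for the alkyne. The electron-rich phenoxide may also be oxidised by traces of air.
- Fallback (sets out from 8 and 4, comes back at 9): the O1–C2 bond is made by metal-catalysed substitution instead of addition. 8 is hydroiodinated (NaI, AcOH, 110 °C, anti addition) to methyl (2Z)-3-iodo-3-(2,4,5-trimethoxyphenyl)prop-2-enoate F4. F4 is coupled with 4 in an Ullmann-type vinylation (CuI, N,N-dimethylglycine, Cs2CO3, dioxane, 80 °C) with retention of geometry to give 9.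

**Step 4.**
- Base-induced oligomerisation and oxidative dimerisation of 7 may outrun the slow oxidative addition of zerovalent palladium to the electron-rich, ortho-substituted iodide.
- Fallback (sets out from 5, comes back at 8): the alkyne is built from a carbonyl group instead of being coupled. 5 is formylated (POCl3, DMF, Vilsmeier–Haack reaction) to 2,4,5-trimethoxybenzaldehyde F5. F5 is converted with CBr4 and PPh3 (Corey–Fuchs olefination) into 1-(2,2-dibromoethenyl)-2,4,5-trimethoxybenzene F6. F6 is treated with n-BuLi (2.1 equiv, THF, −78 °C) and then ClCO2Me to give 8.

**Step 6.**
- Hydroxide may attack C2 with expulsion of the phenoxide (addition–elimination). Acetal loss or protodecarboxylation may occur during acidification.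
- Fallback (sets out from 6 and 4, comes back at 10): the acid is reached by oxidation instead of hydrolysis, through a more electrophilic acceptor.
  - 6 is coupled with propargyl alcohol (PdCl2(PPh3)2, CuI, Et3N) to 3-(2,4,5-trimethoxyphenyl)prop-2-yn-1-ol F7.
  - F7 is oxidised with MnO2 (CH2Cl2) to 3-(2,4,5-trimethoxyphenyl)prop-2-ynal F8.
  - 4 adds to F8 with catalytic DABCO at rt to give (2Z)-3-[4-methoxy-3,5-bis(methoxymethoxy)phenoxy]-3-(2,4,5-trimethoxyphenyl)prop-2-enal F9.
  - Pinnick oxidation (NaClO2, NaH2PO4, 2-methyl-2-butene, t-BuOH/H2O) gives 10.

## Further compounds

F1 | step 7 | 2-iodo-4-methoxy-3,5-bis(methoxymethoxy)phenol | COCOc1cc(O)c(I)c(OCOC)c1OC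
F2 | step 7 | trimethyl[(2,4,5-trimethoxyphenyl)ethynyl]silane | COc1cc(OC)c(C#C[Si](C)(C)C)cc1OC
F3 | step 7 | 1-ethynyl-2,4,5-trimethoxybenzene | C#Cc1cc(OC)c(OC)cc1OC
F4 | step 5 | methyl (2Z)-3-iodo-3-(2,4,5-trimethoxyphenyl)prop-2-enoate | COC(=O)/C=C(\I)c1cc(OC)c(OC)cc1OC
F5 | step 4 | 2,4,5-trimethoxybenzaldehyde | COc1cc(OC)c(C=O)cc1OC
F6 | step 4 | 1-(2,2-dibromoethenyl)-2,4,5-trimethoxybenzene | COc1cc(OC)c(C=C(Br)Br)cc1OC
F7 | step 6 | 3-(2,4,5-trimethoxyphenyl)prop-2-yn-1-ol | OCC#Cc1cc(OC)c(OC)cc1OC
F8 | step 6 | 3-(2,4,5-trimethoxyphenyl)prop-2-ynal | O=CC#Cc1cc(OC)c(OC)cc1OC
F9 | step 6 | (2Z)-3-[4-methoxy-3,5-bis(methoxymethoxy)phenoxy]-3-(2,4,5-trimethoxyphenyl)prop-2-enal | O=C/C=C(\Oc1cc(OCOC)c(OC)c(OCOC)c1)c1cc(OC)c(OC)cc1OC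
A1 | alternative 1 | 1-[2,4-bis(benzyloxy)-6-hydroxy-3-methoxyphenyl]ethan-1-one | CC(=O)c1c(O)cc(OCc2ccccc2)c(OC)c1OCc1ccccc1
A2 | alternative 1 | 2,4,5-trimethoxybenzoyl chloride | COc1cc(OC)c(C(=O)Cl)cc1OC
A3 | alternative 1 | 1-[2,4-bis(benzyloxy)-6-hydroxy-3-methoxyphenyl]-3-(2,4,5-trimethoxyphenyl)propane-1,3-dione | COc1cc(OC)c(C(=O)CC(=O)c2c(O)cc(OCc3ccccc3)c(OC)c2OCc2ccccc2)cc1OC
A4 | alternative 1 | 5,7-dihydroxy-8-methoxy-2-(2,4,5-trimethoxyphenyl)-4H-chromen-4-one | COc1cc(OC)c(-c2cc(=O)c3c(O)cc(O)c(OC)c3o2)cc1OC
A5 | alternative 2 | 6-methoxy-5,7-bis(methoxymethoxy)-4H-chromen-4-one | COCOc1cc2occc(=O)c2c(OCOC)c1OC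
A6 | alternative 3 | 2-methoxybenzene-1,3,5-triol | COc1c(O)cc(O)cc1O
A7 | alternative 3 | ethyl 3-oxo-3-(2,4,5-trimethoxyphenyl)propanoate | CCOC(=O)CC(=O)c1cc(OC)c(OC)cc1OC
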